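**Retrosynthetic overview**
- The target comes from one Lewis-acid unmasking (peri 5-OMe and two MOM ethers) of a fully substituted flavone.
- The 3-methyl-2-oxobutyl chain is put on last, under base, by Pd α-arylation of a 6-bromoflavone with 3-methylbutan-2-one.
- Key disconnection: ring C is cut at O1–C2 and C3–C4, giving a ring A salicylaldehyde and a ring B aryl 1,4-enyne that already carries the prenyl group; the ring-closing bond is aryl-O to C2.
- The ring A aldehyde comes from 2-bromo-1,3-dimethoxybenzene by C–H borylation/oxidation (phenol C–O) and ortho-formylation; the symmetric phenol removes the 6- versus 8-position ambiguity.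
- Ring order: rings A and B are bought as benzenes; ring C (the pyranone) is the only ring formed, in the annulation.

Assumption: the target has no stereocentre and no stereogenic double bond (it is achiral), so "single enantiomer" is taken to mean the single constitution drawn.

**Route**

Step 1
Reactants: 1 2-bromo-1,3-dimethoxybenzene
Product: 3 4-bromo-3,5-dimethoxyphenol, via aryl pinacol boronate 2 (not isolated)
Conditions: [Ir(OMe)(C8H12)]2 (1.5 mol %), 4,4'-di-tert-butyl-2,2'-bipyridine (3 mol %), B2pin2 (1.0 equiv), THF, 80 °C; then 30% H2O2, aq. NaOH, 0 °C → rt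
Reagents that add atoms: bis(pinacolato)diboron CC1(C)OB(OC1(C)C)B1OC(C)(C)C(C)(C)O1 (boron of 2); hydrogen peroxide OO (oxygen of 3)
Why: One-pot iridium-catalysed C–H borylation/oxidation: borylation is sterically controlled and takes the only C–H flanked by two hydrogens (para to Br), and alkaline peroxide turns the C–B bond into the phenol C–O bond without touching the aryl bromide.

Step 2
Reactants: 3 4-bromo-3,5-dimethoxyphenol
Product: 4 3-bromo-6-hydroxy-2,4-dimethoxybenzaldehyde
Conditions: MgCl2, Et3N, (CH2O)n, MeCN, 80 °C; aq. HCl work-up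
Reagents that add atoms: formaldehyde (as paraformaldehyde) C=O
Why: Casnati–Skattebøl ortho-formylation: the magnesium phenoxide delivers formaldehyde only ortho to OH, and because the two ortho positions of 3 are equivalent by symmetry a single salicylaldehyde forms with Br between the two OMe groups, which later fixes the 6-position of ring A.

Step 3
Reactants: 5 2,4-dihydroxybenzaldehyde
Product: 6 2,4-bis(methoxymethoxy)benzaldehyde
Conditions: NaH, MOMCl, DMF, 0 °C → rt
Reagents that add atoms: chloromethyl methyl ether COCCl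
Why: Williamson O-alkylation of both phenoxides (MOM acetal protection), needed because a free ortho OH on ring B would add to the alkyne in later steps.

Step 4
Reactants: 6 2,4-bis(methoxymethoxy)benzaldehyde
Product: 7 1-ethynyl-2,4-bis(methoxymethoxy)benzene
Conditions: dimethyl (1-diazo-2-oxopropyl)phosphonate, K2CO3, MeOH, rt
Reagents that add atoms: dimethyl (1-diazo-2-oxopropyl)phosphonate COP(=O)(OC)C(=[N+]=[N-])C(C)=O
Why: Seyferth–Gilbert homologation with the Ohira–Bestmann reagent converts ArCHO into ArC≡CH under carbonate/methanol, which leaves aryl MOM ethers intact.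

Step 5
Reactants: 7 1-ethynyl-2,4-bis(methoxymethoxy)benzene; 8 1-bromo-3-methylbut-2-ene (prenyl bromide)
Product: 9 2,4-bis(methoxymethoxy)-1-(5-methylhex-4-en-1-yn-1-yl)benzene
Conditions: CuI (10 mol %), K2CO3, Bu4NI (10 mol %), DMF, rt
Reagents that add atoms: none
Why: Copper-acetylide allylation: the copper acetylide displaces the primary allylic bromide at its alpha carbon to give the skipped 1,4-enyne, and the weak base avoids isomerisation to the allene.

Step 6
Reactants: 4 3-bromo-6-hydroxy-2,4-dimethoxybenzaldehyde; 9 2,4-bis(methoxymethoxy)-1-(5-methylhex-4-en-1-yn-1-yl)benzene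
Product: 10 6-bromo-2-[2,4-bis(methoxymethoxy)phenyl]-5,7-dimethoxy-3-(3-methylbut-2-en-1-yl)-4H-chromen-4-one
Conditions: [RhCl2(C5Me5)]2 (2.5 mol %), Cu(OAc)2 (2.2 equiv), t-AmOH, 80 °C, N2
Reagents that add atoms: none
Why: Proposed new method: the phenoxide of 4 binds trivalent rhodium and directs cleavage of the aldehyde C–H bond to a five-membered acyl rhodacycle; the enyne 9 inserts through its alkyne only, the acyl carbon bonding to the CH2-bearing alkyne carbon and rhodium ending on the aryl-bearing carbon (aryl-stabilised alkenyl–rhodium, helped by chelation of the ortho OCH2OMe oxygen); C–O reductive elimination from the seven-membered oxarhodacycle forms the O1–C2 bond of ring C, and Cu(OAc)2 returns monovalent rhodium to trivalent rhodium; 4 has only one OH ortho to CHO, so a single chromone is possible; the closest known reaction type is the rhodium-catalysed oxidative annulation of salicylaldehydes with simple diaryl, dialkyl and aryl–alkyl alkynes to 2,3-disubstituted chromones, not shown for a prenyl-bearing skipped enyne.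

Step 7
Reactants: 10 6-bromo-2-[2,4-bis(methoxymethoxy)phenyl]-5,7-dimethoxy-3-(3-methylbut-2-en-1-yl)-4H-chromen-4-one; 11 3-methylbutan-2-one
Product: 12 2-[2,4-bis(methoxymethoxy)phenyl]-5,7-dimethoxy-6-(3-methyl-2-oxobutyl)-3-(3-methylbut-2-en-1-yl)-4H-chromen-4-one
Conditions: Pd2(dba)3 (2.5 mol %), XPhos (10 mol %), NaOtBu (2.2 equiv), 11 (5 equiv), toluene, 70 °C
Reagents that add atoms: none
Why: Palladium-catalysed ketone alpha-arylation (Buchwald–Hartwig enolate coupling): the sodium enolate of 11 couples at its less hindered methyl side, a bulky biaryl phosphine lets zerovalent palladium insert into the di-ortho-methoxy aryl bromide, and the same hindrance blocks a second arylation.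

Step 8
Reactants: 12 2-[2,4-bis(methoxymethoxy)phenyl]-5,7-dimethoxy-6-(3-methyl-2-oxobutyl)-3-(3-methylbut-2-en-1-yl)-4H-chromen-4-one
Product: 13 2-(2,4-dihydroxyphenyl)-5-hydroxy-7-methoxy-6-(3-methyl-2-oxobutyl)-3-(3-methylbut-2-en-1-yl)-4H-chromen-4-one
Conditions: BCl3 (6 equiv), CH2Cl2, −78 → −10 °C; MeOH, then cold aq. NaHCO3
Reagents that add atoms: none
Why: Chelation-controlled Lewis-acid ether cleavage: BCl3 bound between the C4 carbonyl and the peri 5-OMe removes only that methyl group (7-OMe is not chelated) and cleaves both MOM acetals, while the 5-oxygen stays tied up as a boron chelate until the cold buffered quench, which protects the ortho-hydroxybenzyl ketone from acid-induced furan formation and limits acid contact of the prenyl group.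

**Compound list**
1 | 2-bromo-1,3-dimethoxybenzene | COc1cccc(OC)c1Br | starting material
2 | 2-(4-bromo-3,5-dimethoxyphenyl)-4,4,5,5-tetramethyl-1,3,2-dioxaborolane | COc1cc(cc(OC)c1Br)B1OC(C)(C)C(C)(C)O1 | intermediate
3 | 4-bromo-3,5-dimethoxyphenol | COc1cc(O)cc(OC)c1Br | intermediate
4 | 3-bromo-6-hydroxy-2,4-dimethoxybenzaldehyde | COc1cc(O)c(C=O)c(OC)c1Br | intermediate
5 | 2,4-dihydroxybenzaldehyde | Oc1ccc(C=O)c(O)c1 | starting material
6 | 2,4-bis(methoxymethoxy)benzaldehyde | COCOc1ccc(C=O)c(OCOC)c1 | intermediate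
7 | 1-ethynyl-2,4-bis(methoxymethoxy)benzene | COCOc1ccc(C#C)c(OCOC)c1 | intermediate
8 | 1-bromo-3-methylbut-2-ene | CC(C)=CCBr | starting material
9 | 2,4-bis(methoxymethoxy)-1-(5-methylhex-4-en-1-yn-1-yl)benzene | COCOc1ccc(C#CCC=C(C)C)c(OCOC)c1 | intermediate
10 | 6-bromo-2-[2,4-bis(methoxymethoxy)phenyl]-5,7-dimethoxy-3-(3-methylbut-2-en-1-yl)-4H-chromen-4-one | COc1cc2oc(-c3ccc(OCOC)cc3OCOC)c(CC=C(C)C)c(=O)c2c(OC)c1Br | intermediate
11 | 3-methylbutan-2-one | CC(C)C(C)=O | starting material
12 | 2-[2,4-bis(methoxymethoxy)phenyl]-5,7-dimethoxy-6-(3-methyl-2-oxobutyl)-3-(3-methylbut-2-en-1-yl)-4H-chromen-4-one | COc1cc2oc(-c3ccc(OCOC)cc3OCOC)c(CC=C(C)C)c(=O)c2c(OC)c1CC(=O)C(C)C | intermediate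
13 | 2-(2,4-dihydroxyphenyl)-5-hydroxy-7-methoxy-6-(3-methyl-2-oxobutyl)-3-(3-methylbut-2-en-1-yl)-4H-chromen-4-one | COc1cc2oc(-c3ccc(O)cc3O)c(CC=C(C)C)c(=O)c2c(O)c1CC(=O)C(C)C | target

**Totals**
Total step count: 8. Longest linear sequence: 6 (steps 3, 4, 5, 6, 7, 8). If 4-bromo-3,5-dimethoxyphenol is bought instead of made, step 1 drops out.

**Three steps most likely to fail**

Step 6 (the new annulation). The prenyl alkene or the doubly activated CH2 of the enyne may interfere (coordination, isomerisation), or the crowded aldehyde may decarbonylate. The fallback uses only known chemistry, sets out from 3, 6 and 8, and comes back at 10. Ortho-C-acetylation of 3 (AcOH, BF3·OEt2, 90 °C; symmetry again gives one isomer) gives 1-(3-bromo-6-hydroxy-2,4-dimethoxyphenyl)ethan-1-one F1. Pinnick oxidation of 6 (NaClO2, NaH2PO4, 2-methylbut-2-ene) gives 2,4-bis(methoxymethoxy)benzoic acid F2. Carbodiimide/DMAP esterification of the two gives 2-acetyl-4-bromo-3,5-dimethoxyphenyl 2,4-bis(methoxymethoxy)benzoate F3. Baker–Venkataraman rearrangement (KOtBu, THF) gives 1-(3-bromo-6-hydroxy-2,4-dimethoxyphenyl)-3-[2,4-bis(methoxymethoxy)phenyl]propane-1,3-dione F4. C-prenylation of the diketone with 8 (K2CO3, acetone) gives 1-(3-bromo-6-hydroxy-2,4-dimethoxyphenyl)-3-[2,4-bis(methoxymethoxy)phenyl]-2-(3-methylbut-2-en-1-yl)propane-1,3-dione F5. Mild cyclodehydration (pyridinium tosylate, toluene, 80 °C) closes the same O1–C2 bond and gives 10.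

Step 7 (α-arylation on the crowded, base-exposed bromoflavone). The fallback moves the C–C coupling to the start, where only an aryl bromide is present; it sets out from 1 and 11 and comes back at 12. α-Arylation of 11 with 1 under the step 7 conditions gives 1-(2,6-dimethoxyphenyl)-3-methylbutan-2-one F6. C–H borylation as in step 1 gives 1-[2,6-dimethoxy-4-(4,4,5,5-tetramethyl-1,3,2-dioxaborolan-2-yl)phenyl]-3-methylbutan-2-one F7 (not isolated), and oxidation gives 1-(4-hydroxy-2,6-dimethoxyphenyl)-3-methylbutan-2-one F8. Ortho-formylation under Rieche conditions (Cl2CHOMe, TiCl4, CH2Cl2, −78 → 0 °C, chosen to avoid aldol of the ketone with formaldehyde) gives 6-hydroxy-2,4-dimethoxy-3-(3-methyl-2-oxobutyl)benzaldehyde F9. Annulation of F9 with 9 under the step 6 conditions gives 12 directly.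

Step 8 (one-pot unmasking next to a prenyl group and an ortho-hydroxybenzyl ketone). The fallback splits the unmasking into two orthogonal operations, from 12 back to 13. MgI2·OEt2 (toluene/THF, 60 °C) cleaves only the chelated 5-OMe and gives 2-[2,4-bis(methoxymethoxy)phenyl]-5-hydroxy-7-methoxy-6-(3-methyl-2-oxobutyl)-3-(3-methylbut-2-en-1-yl)-4H-chromen-4-one F10. Acetal exchange (2 M HCl in MeOH/THF, 35 °C, short contact) then removes the two MOM groups and gives 13.

**Further compounds**
F1 | step 6 | 1-(3-bromo-6-hydroxy-2,4-dimethoxyphenyl)ethan-1-one | CC(=O)c1c(O)cc(OC)c(Br)c1OC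
F2 | step 6 | 2,4-bis(methoxymethoxy)benzoic acid | COCOc1ccc(C(=O)O)c(OCOC)c1
F3 | step 6 | 2-acetyl-4-bromo-3,5-dimethoxyphenyl 2,4-bis(methoxymethoxy)benzoate | CC(=O)c1c(OC(=O)c2ccc(OCOC)cc2OCOC)cc(OC)c(Br)c1OC
F4 | step 6 | 1-(3-bromo-6-hydroxy-2,4-dimethoxyphenyl)-3-[2,4-bis(methoxymethoxy)phenyl]propane-1,3-dione | COCOc1ccc(C(=O)CC(=O)c2c(O)cc(OC)c(Br)c2OC)c(OCOC)c1
F5 | step 6 | 1-(3-bromo-6-hydroxy-2,4-dimethoxyphenyl)-3-[2,4-bis(methoxymethoxy)phenyl]-2-(3-methylbut-2-en-1-yl)propane-1,3-dione | COCOc1ccc(C(=O)C(CC=C(C)C)C(=O)c2c(O)cc(OC)c(Br)c2OC)c(OCOC)c1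
F6 | step 7 | 1-(2,6-dimethoxyphenyl)-3-methylbutan-2-one | COc1cccc(OC)c1CC(=O)C(C)C
F7 | step 7 | 1-[2,6-dimethoxy-4-(4,4,5,5-tetramethyl-1,3,2-dioxaborolan-2-yl)phenyl]-3-methylbutan-2-one | COc1cc(cc(OC)c1CC(=O)C(C)C)B1OC(C)(C)C(C)(C)O1
F8 | step 7 | 1-(4-hydroxy-2,6-dimethoxyphenyl)-3-methylbutan-2-one | COc1cc(O)cc(OC)c1CC(=O)C(C)C
F9 | step 7 | 6-hydroxy-2,4-dimethoxy-3-(3-methyl-2-oxobutyl)benzaldehyde | COc1cc(O)c(C=O)c(OC)c1CC(=O)C(C)C
F10 | step 8 | 2-[2,4-bis(methoxymethoxy)phenyl]-5-hydroxy-7-methoxy-6-(3-methyl-2-oxobutyl)-3-(3-methylbut-2-en-1-yl)-4H-chromen-4-one | COc1cc2oc(-c3ccc(OCOC)cc3OCOC)c(CC=C(C)C)c(=O)c2c(O)c1CC(=O)C(C)C
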